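## The problem

Compound 15 is a cis-fused 3,7-dioxabicyclo[3.3.0]octan-2-one. A γ-lactone (C1, C2, O3, C4, C5) and a tetrahydrofuran (C1, C5, C6, O7, C8) share the C1–C5 bond; C4 carries the guaiacyl ring and C8 the catechol ring. The four contiguous stereocentres are 1S, 4S, 5R and 8S: H1 and H5 are cis, and both aryl groups lie on the convex face, trans to the neighbouring ring bonds C5–C6 and C1–C2. Only C5 is neither enolisable nor benzylic, so it must carry the absolute configuration. C1 can then be set from C5 by enolate chemistry on a lactone, and C4 and C8, each next to one bridgehead, can be set last by capture of benzylic cations. The same benzylic C–O bonds are the fragile part: both are para to an oxygenated ring position, ionise in acid, can be hydrogenolysed, and give quinone methides with base once the phenols are free. The O7–C8 bond is also β to the lactone carbonyl and is expelled when C1 is deprotonated, and the free catechol is sensitive to air. The phenols therefore stay masked to the end, no base is used once O7–C8 exists, and acid steps are kept short and cold. The feature that opens the route is that C1 is an acceptor carbon (α to C2=O), C4 is a donor carbon (benzylic to a para-oxygenated arene), and C6 carries the oxygen that becomes O7. A diazoacetate on that oxygen holds a C1 carbenoid over a C5=C4 styrene bond; the addition makes C1–C5 and a C1–C4 bond absent from the target, and acid can break C1–C4 again because it joins acceptor to donor.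

## Retrosynthesis

**15 from 14.** No skeletal bond is cut; the three phenols are unmasked from the tribenzyl ether 14. Benzyl ethers survive carbenoids, acid, amide bases and hydroxide, and they leave under neutral conditions, which a free para-hydroxybenzylic lactone needs. The forward step must cleave three aryl benzyl ethers without touching the two ring benzylic C–O bonds.

**14 from 13, and 13 from 12.** The cuts are O3–C4 and O7–C8, both benzylic C–O bonds, giving the seco acid 13, which comes from lactone 12 by saponification. The neighbouring cut, C1–C8 on a preformed γ-aryl lactone, was set aside for two reasons. An intermolecular aldol there places C8 trans to C6, which is wrong. The tethered version through an oxocarbenium ion on O7 is a 5-endo closure whose facial sense at C8 is not secured. In 13 both benzylic carbons are acyclic and their configuration is irrelevant. The forward step asks that both ionise, that the carboxyl closes on C4 and the C6 hydroxyl on C8, and that each aryl group ends exo.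

**12 from 9 and 10.** The cut is C1–C8, an aldol between the enolate of lactone 9 and the commercial aldehyde 10. The choice of lactone is the decisive point. About the C1–C5 bond, C1 carries C2, C8 and H, and C5 carries C4, C6 and H. In the target C2 faces C4, C8 faces C6 and H faces H. A turn of one third about C1–C5 puts C2 opposite C6, which is the lactone of 9 and 12; C8 then faces H5 and C4 faces H1, so the two side chains are trans. The ordinary trans aldol on the lactone closed through the C6 oxygen therefore already holds the C1/C5 relation of the cis-fused target. The forward reaction needs only the usual anti approach to a β-substituted butyrolactone enolate.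

**9 from 8.** The C1–C4 bond is reconnected: 9 is the adduct of methanol across the donor–acceptor bond of cyclopropane lactone 8. Opening 8 through its own carboxyl would give the γ-aryl lactone directly, but that lactone alkylates trans in the wrong sense (see above), so an external nucleophile is used and the C6–O lactone is kept. The methoxy carbon needs no control, because step 8 ionises it. The forward step must break only C1–C4 and leave C5 intact.

**8 from 7.** The cuts are C1–C5 and C1–C4, the two bonds a C1 carbenoid forms with the C5=C4 double bond. This removes both rings and all three stereocentres of 8 and leaves the achiral diazoacetate 7. It is preferred to any cut that sets C5 by auxiliary or resolution because the absolute configuration comes from a catalyst. The forward step needs enantioface control on an E-aryl alkene, the one demanding requirement of the route.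

**7 from 6, 6 from 4 and 5, 4 from 3, 3 from 1 and 2.** Standard ester disconnections: diazoacetate from bromoacetate 6, bromoacetate from alcohol 4 and bromoacetyl bromide 5, alcohol 4 by reduction of ester 3, and 3 from ferulic acid 1 and benzyl bromide 2.

## Roads not taken

**Alternative 1:** The cut is C1–C5, made across the nine-membered (Z)-alkenyl lactone A2, in which O7–C8 and the ester are already in place. Forward, the silyl ketene acetal of A2 undergoes an Ireland–Claisen rearrangement through a boat transition state and contracts to the tetrahydrofuran acid A1 (carboxyl on C1, vinyl on C5, aryl on C8).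
- Merits: one pericyclic step reads the cis C1/C5 and trans C1/C8 relations from a defined transition state, and C8 never passes through a cation.
- Weak points: A2 is a medium ring whose closure must beat oligomerisation and deliver the Z alkene. The absolute configuration has to be installed at C8 before the key step by a separate asymmetric operation. After A1 the vinyl group still has to be cleaved and arylated to create C4.
- Comparison: this road is better than the chosen plan at C8 and C1, which here rest on cation capture and on a trans aldol. Against that, the chosen plan has its asymmetric step catalytic and placed on a four-step substrate, needs no medium ring, and sets both benzylic centres in one operation.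

**Alternative 2:** The cuts are C8–C1 and C6–C5. Forward, CsF releases a nonstabilised carbonyl ylide (C8, O7, C6) from the α-silyl chloromethyl ether A5; it adds to the butenolide A4 anti to the C4 aryl group and gives A3, the tri-O-benzyl ether of the target (the same compound as 14).
- Merits: the bicyclic skeleton arises in one step from two fragments, and the cis fusion is automatic.
- Weak points: the only stereocentre of A4 is benzylic and vinylogously α to the carbonyl, so basic fluoride can racemise it through the 2-oxidofuran. The ylide is unsymmetrical, so two regiochemistries and two aryl orientations are possible, and nothing in either partner decides C8. Enantioenriched A4 needs an asymmetric synthesis of its own.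
- Comparison: this road is clearly shorter and more convergent. Against that, the chosen plan assigns every stereocentre to a control element and carries the absolute configuration at C5, which cannot epimerise.

**Alternative 3:** The cuts are O7–C8 and C1–C5. Forward, a zerovalent palladium catalyst (Pd2(dba)3 with a chiral bisphosphine) opens 2-vinyloxirane A8 to an alkoxide-bearing π-allyl cation. The alkoxide adds to C8 of the arylidene malonate A7, and the malonate carbon C1 closes on the inner allyl carbon C5 to give the tetrahydrofuran diester A6.
- Merits: catalytic absolute control, trivial partners, and the ether ring with C8 and C5 made in one step.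
- Weak points: the oxa-Michael addition is reversible, so the required 2,4-trans relation is not secured. The vinyl group must still be converted into C4. One ester must be removed from C1 while O7–C8 is β to it, and the dealkoxycarbonylation passes through a C1 enolate that can expel O7 and open the ring.
- Comparison: this road equals the chosen plan in using asymmetric catalysis and is better in forming the ether ring directly. Against that, the chosen plan discards no carbon and generates no C1 anion once O7–C8 exists.

Key step: step 5

Remark on the catalyst: the sense of induction is assumed to follow allyl diazoacetate, where S-configured carboxamidate ligands give the (1R,5S)-lactone. The (1S,5R,6R)-lactone 8 therefore calls for the R-configured catalyst, whose ligand derives from D-asparagine. If the aryl substrate responds in the opposite sense, the S-configured catalyst is used and nothing else changes.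

Remark on mixtures: the benzylic carbons bearing OMe in 9, 11, 12 and 13 and OH in 12 and 13 are carried as epimer mixtures and are written without descriptors in the SMILES, since step 8 ionises both.

## Route

Step 1
Reactants: 1 ferulic acid; 2 benzyl bromide
Product: 3 benzyl (E)-3-(4-benzyloxy-3-methoxyphenyl)acrylate
Conditions: 2 (2.3 equiv), K2CO3, DMF, 60 °C
Reagents that add atoms: none
Why: Double SN2 O-alkylation (Williamson etherification of the phenoxide and alkylation of the carboxylate); the E alkene is untouched and no stereocentre is formed.

Step 2
Reactants: 3 benzyl (E)-3-(4-benzyloxy-3-methoxyphenyl)acrylate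
Product: 4 (E)-3-(4-benzyloxy-3-methoxyphenyl)prop-2-en-1-ol
Conditions: i-Bu2AlH (2.5 equiv), CH2Cl2, −78 to 0 °C; aqueous potassium sodium tartrate
Reagents that add atoms: none
Why: 1,2-Reduction of a conjugated ester by an aluminium hydride gives the allylic alcohol; the aryl benzyl ether and the alkene geometry are not affected, and the released benzyl alcohol is separated.

Step 3
Reactants: 4 (E)-3-(4-benzyloxy-3-methoxyphenyl)prop-2-en-1-ol; 5 bromoacetyl bromide
Product: 6 (E)-3-(4-benzyloxy-3-methoxyphenyl)allyl bromoacetate
Conditions: NaHCO3, MeCN, 0 °C
Reagents that add atoms: none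
Why: Acylation of a primary allylic alcohol by an acid bromide; the hydrogen carbonate buffer removes HBr so that the electron-rich cinnamyl system does not ionise.

Step 4
Reactants: 6 (E)-3-(4-benzyloxy-3-methoxyphenyl)allyl bromoacetate
Product: 7 (E)-3-(4-benzyloxy-3-methoxyphenyl)allyl diazoacetate
Conditions: TsNHNHTs (2 equiv), DBU (5 equiv), THF, 0 °C
Reagents that add atoms: N,N'-ditosylhydrazine, Cc1ccc(cc1)S(=O)(=O)NNS(=O)(=O)c1ccc(C)cc1
Why: Diazoacetate synthesis from a bromoacetate: N-alkylation of the ditosylhydrazine anion followed by two base-induced losses of sulfinate gives the diazo ester under mild conditions that leave the alkene geometry intact.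

Step 5
Reactants: 7 (E)-3-(4-benzyloxy-3-methoxyphenyl)allyl diazoacetate
Product: 8 (1S,5R,6R)-6-(4-benzyloxy-3-methoxyphenyl)-3-oxabicyclo[3.1.0]hexan-2-one (aryl exo)
Conditions: Rh2(4R-MPPIM)4 [dirhodium tetrakis(methyl 1-(3-phenylpropanoyl)-2-oxoimidazolidine-4(R)-carboxylate)] (1 mol%), CH2Cl2, reflux, slow addition of 7
Reagents that add atoms: none
Why: The carboxamidate-bridged dirhodium catalyst takes up the diazo carbon of 7 with loss of N2 to give an electrophilic carbenoid at C1, which adds in one concerted, asynchronous step across the tethered C5=C4 double bond and forms C1–C5 and the temporary C1–C4 bond. The closest known reaction type is the enantioselective intramolecular cyclopropanation of allylic diazoacetates with chiral dirhodium carboxamidates. The lactone ring (C1, C2, ester O, C6, C5) closes in the 5-exo sense, C1 bonding to the near alkene carbon C5 while C4 stays outside, and the three-membered ring closes by the accompanying [2+1] addition at C4. C5, and with it C1, is fixed by the alkene enantioface that the chiral pocket of the catalyst admits, and the R-configured ligand set is chosen to deliver the (1S,5R) ring fusion. C1 and C5 can only be cis because a three-membered ring fused to a five-membered ring allows nothing else, and the aryl group at C4 (C6 of the bicycle) ends exo because the E geometry of 7 is transferred stereospecifically. The step needs cyclopropanation to win over carbene dimerisation, insertion into benzylic C–H bonds and addition to the arenes; slow addition keeps 7 dilute, and the electron-rich styrene bond held five atoms from C1 is the best nucleophile within reach. The imidazolidinone carboxamidate is preferred to the pyrrolidinone parent because E-aryl alkenes are the class that the parent differentiates least well.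

Step 6
Reactants: 8 (1S,5R,6R)-6-(4-benzyloxy-3-methoxyphenyl)-3-oxabicyclo[3.1.0]hexan-2-one
Product: 9 (4R)-4-[(4-benzyloxy-3-methoxyphenyl)(methoxy)methyl]dihydrofuran-2(3H)-one (epimer mixture at the methoxy carbon)
Conditions: TfOH (5 mol%), MeOH (10 equiv), CH2Cl2, 0 °C to rt; concentrate from toluene
Reagents that add atoms: methanol, CO
Why: Acid-catalysed homoconjugate addition of an alcohol to a donor–acceptor cyclopropane: the protonated lactone carbonyl accepts, the C1–C4 bond (the only ring bond that both overlaps with the carbonyl and carries the aryl donor) breaks, and methanol captures the benzylic carbon. C5 is not involved and keeps its configuration; any methyl ester formed by lactone methanolysis recloses on concentration.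

Step 7
Reactants: 9 (4R)-4-[(4-benzyloxy-3-methoxyphenyl)(methoxy)methyl]dihydrofuran-2(3H)-one; 10 3,4-bis(benzyloxy)benzaldehyde
Product: 12 (3S,4R)-3-{[3,4-bis(benzyloxy)phenyl](hydroxy)methyl}-4-[(4-benzyloxy-3-methoxyphenyl)(methoxy)methyl]dihydrofuran-2(3H)-one (3,4-trans; epimer mixture at both benzylic carbons), via lithium enolate 11 (not isolated)
Conditions: LiN(i-Pr)2 (1.1 equiv), THF, −78 °C; then 10; AcOH, −78 °C
Reagents that add atoms: none
Why: Lithium enolate aldol addition; the aldehyde approaches the butyrolactone enolate anti to the substituent on the neighbouring ring carbon, which sets C1 (S) trans to the C5 side chain, the relation that becomes the cis ring fusion. The carbinol carbon forms as a mixture that step 8 erases, and the cold acidic quench prevents retro-aldol cleavage.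

Step 8
Reactants: 12 (3S,4R)-3-{[3,4-bis(benzyloxy)phenyl](hydroxy)methyl}-4-[(4-benzyloxy-3-methoxyphenyl)(methoxy)methyl]dihydrofuran-2(3H)-one
Product: 14 (1S,4S,5R,8S)-8-[3,4-bis(benzyloxy)phenyl]-4-(4-benzyloxy-3-methoxyphenyl)-3,7-dioxabicyclo[3.3.0]octan-2-one, via seco hydroxy acid 13 (not isolated)
Conditions: LiOH, THF/H2O, 0 °C; 1 M HCl to pH 4, cold extraction; then CF3CO2H (5 equiv), CH2Cl2, −20 to 0 °C
Reagents that add atoms: lithium hydroxide, [Li+].[OH-]
Why: Saponification frees the C2 carboxyl and the C6 hydroxyl, and the cold, weakly acidic work-up delivers 13 before it can relactonise. In CF3CO2H both benzylic C–O bonds ionise to para-alkoxybenzyl cations and each is captured in a 5-exo closure, the carboxyl at C4 (benzylic SN1 lactonisation) and the C6 hydroxyl at C8 (SN1 cycloetherification), with the cis ring fusion already encoded in the trans C1/C5 relation of 12. Allylic 1,3-strain holds H5 and H1 in the plane of the respective cations, so each aryl group should end trans to the adjacent ring bond, which is exo at C4 (S) and at C8 (S).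

Step 9
Reactants: 14 (1S,4S,5R,8S)-8-[3,4-bis(benzyloxy)phenyl]-4-(4-benzyloxy-3-methoxyphenyl)-3,7-dioxabicyclo[3.3.0]octan-2-one
Product: 15 (1S,4S,5R,8S)-8-(3,4-dihydroxyphenyl)-4-(4-hydroxy-3-methoxyphenyl)-3,7-dioxabicyclo[3.3.0]octan-2-one
Conditions: H2 (1 atm), 10% Pd/C, EtOAc/THF, rt, stopped at three equivalents of H2
Reagents that add atoms: none
Why: Heterogeneous hydrogenolysis of three aryl benzyl ethers; under neutral conditions at atmospheric pressure these should be cleaved much faster than the benzylic lactone C4–O3 and ether C8–O7 bonds. No stereocentre is touched and no base is present that could open the para-hydroxybenzylic positions.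

## Compound list

1 | ferulic acid | COc1cc(/C=C/C(=O)O)ccc1O | starting material
2 | benzyl bromide | BrCc1ccccc1 | starting material
3 | benzyl (E)-3-(4-benzyloxy-3-methoxyphenyl)acrylate | COc1cc(/C=C/C(=O)OCc2ccccc2)ccc1OCc1ccccc1 | intermediate
4 | (E)-3-(4-benzyloxy-3-methoxyphenyl)prop-2-en-1-ol | COc1cc(/C=C/CO)ccc1OCc1ccccc1 | intermediate
5 | bromoacetyl bromide | BrCC(=O)Br | starting material
6 | (E)-3-(4-benzyloxy-3-methoxyphenyl)allyl bromoacetate | COc1cc(/C=C/COC(=O)CBr)ccc1OCc1ccccc1 | intermediate
7 | (E)-3-(4-benzyloxy-3-methoxyphenyl)allyl diazoacetate | COc1cc(/C=C/COC(=O)C=[N+]=[N-])ccc1OCc1ccccc1 | intermediate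
8 | (1S,5R,6R)-6-(4-benzyloxy-3-methoxyphenyl)-3-oxabicyclo[3.1.0]hexan-2-one | O=C1OC[C@@H]2[C@@H](c3ccc(OCc4ccccc4)c(OC)c3)[C@H]12 | intermediate
9 | (4R)-4-[(4-benzyloxy-3-methoxyphenyl)(methoxy)methyl]dihydrofuran-2(3H)-one, epimer mixture at the methoxy carbon | O=C1OC[C@H](C(OC)c2ccc(OCc3ccccc3)c(OC)c2)C1 | intermediate
10 | 3,4-bis(benzyloxy)benzaldehyde | O=Cc1ccc(OCc2ccccc2)c(OCc2ccccc2)c1 | starting material
11 | lithium enolate of 9 (formed in the flask) | [Li+].[O-]C1=C[C@@H](C(OC)c2ccc(OCc3ccccc3)c(OC)c2)CO1 | intermediate
12 | (3S,4R)-3-{[3,4-bis(benzyloxy)phenyl](hydroxy)methyl}-4-[(4-benzyloxy-3-methoxyphenyl)(methoxy)methyl]dihydrofuran-2(3H)-one, epimer mixture at both benzylic carbons | O=C1OC[C@H](C(OC)c2ccc(OCc3ccccc3)c(OC)c2)[C@H]1C(O)c1ccc(OCc2ccccc2)c(OCc2ccccc2)c1 | intermediate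
13 | (2S,3R)-2-{[3,4-bis(benzyloxy)phenyl](hydroxy)methyl}-4-(4-benzyloxy-3-methoxyphenyl)-3-(hydroxymethyl)-4-methoxybutanoic acid (formed in the flask), epimer mixture at both benzylic carbons | OC(=O)[C@H](C(O)c1ccc(OCc2ccccc2)c(OCc2ccccc2)c1)[C@H](CO)C(OC)c1ccc(OCc2ccccc2)c(OC)c1 | intermediate
14 | (1S,4S,5R,8S)-8-[3,4-bis(benzyloxy)phenyl]-4-(4-benzyloxy-3-methoxyphenyl)-3,7-dioxabicyclo[3.3.0]octan-2-one | COc1cc([C@H]2OC(=O)[C@H]3[C@@H]2CO[C@@H]3c2ccc(OCc4ccccc4)c(OCc4ccccc4)c2)ccc1OCc1ccccc1 | intermediate
15 | (1S,4S,5R,8S)-8-(3,4-dihydroxyphenyl)-4-(4-hydroxy-3-methoxyphenyl)-3,7-dioxabicyclo[3.3.0]octan-2-one | COc1cc([C@H]2OC(=O)[C@H]3[C@@H]2CO[C@@H]3c2ccc(O)c(O)c2)ccc1O | target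

## Step count and least certain steps

Total: 9 steps. Longest linear sequence: 9 steps (1 to 15); aldehyde 10 enters at step 7.

**Step 5 (key step).** The likely failure is incomplete enantioface discrimination, because E-disubstituted allylic diazoacetates are the class that carboxamidate catalysts differentiate least reliably; material may also be lost to carbene dimerisation if 7 accumulates. The fallback uses the fact that step 6 erases the configuration at C4, so the alkene geometry is free and the Z series, which this catalyst family handles best, can be used. Setting out from 4, triplet-sensitised E-to-Z isomerisation (fac-Ir(ppy)3, blue light, MeCN) would give (Z)-3-(4-benzyloxy-3-methoxyphenyl)prop-2-en-1-ol F1. Acylation with 5 under the conditions of step 3 would give (Z)-3-(4-benzyloxy-3-methoxyphenyl)allyl bromoacetate F2, and ditosylhydrazine with DBU the (Z)-diazoacetate F3. Cyclopropanation with Rh2(5R-MEPY)4, dirhodium tetrakis[methyl 2-oxopyrrolidine-5(R)-carboxylate], would give the endo-aryl lactone (1S,5R,6S)-6-(4-benzyloxy-3-methoxyphenyl)-3-oxabicyclo[3.1.0]hexan-2-one F4, which has the same C1 and C5 as 8. The conditions of step 6 would open F4 to 9, where the fallback rejoins the route.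

**Step 8.** Four things may go wrong:
- relactonisation of 13 onto the C6 hydroxyl before ionisation;
- capture of one benzylic cation by the other benzylic oxygen;
- proton loss from the C8 cation to an α-arylidene acid;
- drift of the kinetic exo preference towards an equilibrium mixture on long exposure to acid.

The fallback omits the saponification and changes the mechanism from carboxyl capture to acyl migration. Setting out from 12, aqueous acid (HClO4 in aqueous THF) would exchange the C4 methoxy group for hydroxyl, and the acyl group would migrate from the C6 oxygen to the C4 oxygen to give (3S,4R)-5-(4-benzyloxy-3-methoxyphenyl)-3-{[3,4-bis(benzyloxy)phenyl](hydroxy)methyl}-4-(hydroxymethyl)dihydrofuran-2(3H)-one F5. Its freed primary hydroxyl closes on the C8 cation, and C4 is corrected by reversible ionisation of the benzylic lactone bond; the fallback rejoins the route at 14.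

**Step 6.** The lactone is a single acceptor, so ionisation may be slow; forcing it risks proton loss from the C4 cation, which would erode C5, and loss of the benzyl ether. The fallback lets the carboxyl capture the cation intramolecularly and then changes the lactone. Setting out from 8, saponification with LiOH and treatment of the hydroxy acid with CF3CO2H in wet CH2Cl2 should give the trans γ-aryl lactone (4R,5S)-5-(4-benzyloxy-3-methoxyphenyl)-4-(hydroxymethyl)dihydrofuran-2(3H)-one F6. Methanolic HCl would then ionise its benzylic lactone C–O bond, methanol would capture C4, and the acid would relactonise on the primary hydroxyl; the fallback rejoins the route at 9.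

**Step 7.** Reversal of the aldol addition on warming or incomplete conversion with the hindered enolate may occur. The fallback replaces addition by acylation and reduction. Setting out from 9, LiN(SiMe3)2 (2.2 equiv) and methyl 3,4-bis(benzyloxy)benzoate would give the β-keto lactone (3S,4R)-3-[3,4-bis(benzyloxy)benzoyl]-4-[(4-benzyloxy-3-methoxyphenyl)(methoxy)methyl]dihydrofuran-2(3H)-one F7, which settles trans at its acidic C1. NaBH4 in MeOH at −20 °C would reduce the ketone; the fallback rejoins the route at 12.

## Further compounds

F1 | step 5 | (Z)-3-(4-benzyloxy-3-methoxyphenyl)prop-2-en-1-ol | COc1cc(/C=C\CO)ccc1OCc1ccccc1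
F2 | step 5 | (Z)-3-(4-benzyloxy-3-methoxyphenyl)allyl bromoacetate | COc1cc(/C=C\COC(=O)CBr)ccc1OCc1ccccc1
F3 | step 5 | (Z)-3-(4-benzyloxy-3-methoxyphenyl)allyl diazoacetate | COc1cc(/C=C\COC(=O)C=[N+]=[N-])ccc1OCc1ccccc1
F4 | step 5 | (1S,5R,6S)-6-(4-benzyloxy-3-methoxyphenyl)-3-oxabicyclo[3.1.0]hexan-2-one (aryl endo) | O=C1OC[C@@H]2[C@H](c3ccc(OCc4ccccc4)c(OC)c3)[C@H]12
F5 | step 8 | (3S,4R)-5-(4-benzyloxy-3-methoxyphenyl)-3-{[3,4-bis(benzyloxy)phenyl](hydroxy)methyl}-4-(hydroxymethyl)dihydrofuran-2(3H)-one, mixture at C5 and at the carbinol carbon | COc1cc(C2OC(=O)[C@H](C(O)c3ccc(OCc4ccccc4)c(OCc4ccccc4)c3)[C@@H]2CO)ccc1OCc1ccccc1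
F6 | step 6 | (4R,5S)-5-(4-benzyloxy-3-methoxyphenyl)-4-(hydroxymethyl)dihydrofuran-2(3H)-one | COc1cc([C@H]2OC(=O)C[C@@H]2CO)ccc1OCc1ccccc1
F7 | step 7 | (3S,4R)-3-[3,4-bis(benzyloxy)benzoyl]-4-[(4-benzyloxy-3-methoxyphenyl)(methoxy)methyl]dihydrofuran-2(3H)-one | O=C1OC[C@H](C(OC)c2ccc(OCc3ccccc3)c(OC)c2)[C@H]1C(=O)c1ccc(OCc2ccccc2)c(OCc2ccccc2)c1
A1 | alternative 1 | 2-[3,4-bis(benzyloxy)phenyl]-4-vinyltetrahydrofuran-3-carboxylic acid (2,3-trans, 3,4-cis) | OC(=O)[C@H]1[C@@H](C=C)CO[C@@H]1c1ccc(OCc2ccccc2)c(OCc2ccccc2)c1
A2 | alternative 1 | (Z)-4-[3,4-bis(benzyloxy)phenyl]-1,5-dioxacyclonon-7-en-2-one, configured at C4 as C8 of the target | O=C1C[C@@H](c2ccc(OCc3ccccc3)c(OCc3ccccc3)c2)OC/C=C\CO1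
A3 | alternative 2 | tri-O-benzyl ether of the target, identical with 14 | COc1cc([C@H]2OC(=O)[C@H]3[C@@H]2CO[C@@H]3c2ccc(OCc4ccccc4)c(OCc4ccccc4)c2)ccc1OCc1ccccc1
A4 | alternative 2 | (S)-5-(4-benzyloxy-3-methoxyphenyl)furan-2(5H)-one | O=C1C=C[C@@H](c2ccc(OCc3ccccc3)c(OC)c2)O1
A5 | alternative 2 | chloromethyl [3,4-bis(benzyloxy)phenyl](trimethylsilyl)methyl ether | C[Si](C)(C)C(OCCl)c1ccc(OCc2ccccc2)c(OCc2ccccc2)c1
A6 | alternative 3 | dimethyl 2-[3,4-bis(benzyloxy)phenyl]-4-vinyltetrahydrofuran-3,3-dicarboxylate (2,4-trans) | COC(=O)C1(C(=O)OC)[C@@H](C=C)CO[C@@H]1c1ccc(OCc2ccccc2)c(OCc2ccccc2)c1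
A7 | alternative 3 | dimethyl 2-[3,4-bis(benzyloxy)benzylidene]malonate | COC(=O)C(=Cc1ccc(OCc2ccccc2)c(OCc2ccccc2)c1)C(=O)OC
A8 | alternative 3 | 2-vinyloxirane | C=CC1CO1
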